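**Plan**
Retrosynthesis: the C3–aroyl and C5–geranyl bonds are cut last (two lithiations of a methyl enol ether); C3 is then taken out of ring A (C1–C2–C3–C4–C5–C9), and the C5–C6 and C1–C8 bonds of ring B are cut back to a cyclopentanetrione and an enal.
Enabling feature: C3 lies between the C2 and C4 carbonyls, so without it ring A is the five-membered ring C1–C2(=O)–C4(=O)–C5–C9(=O), a bridged vicinal trione whose strained, non-enolisable 1,2-dione accepts one diazomethane carbon by acyl shift.
Forward: five-membered ring first (double Claisen); ring B (C5–C6–C7–C8–C1–C9) by Michael/elimination/Michael annulation; one-carbon ring expansion to ring A; C7 and C1 allyl groups to prenyl; bridgehead geranylation at C5; C3 aroylation; deprotection.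
Stereochemistry: C1 and C5 are set together in the annulation by a chiral ammonium ion pair (the one-carbon bridge can only be cis). C7 follows by thermodynamic control (aldehyde exo, anti to the C2–C4 bridge). The ring expansion and both lithiations leave all three centres untouched.

Key step: step 7

Assumption: the target is a tautomeric 2-acyl-1,3-diketone; the drawn C4 enol and the C2 enol are one compound, so hydrolysis of a C2 methyl enol ether delivers the target.

**Step 1**
Reactants: 1 hex-5-en-2-one; 2 diethyl oxalate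
Product: 4 ethyl 2-oxo-2-[2,3,5-trioxo-4-(prop-2-en-1-yl)cyclopentyl]acetate, via diketo ester 3 (not isolated)
Conditions: NaOEt (2.5 equiv), 2 (2 equiv), EtOH, 0 °C to reflux; then cold aq. HCl
Reagents that add atoms: none
Why: Double Claisen condensation of a methyl ketone with diethyl oxalate (the classical cyclopentane-1,2,4-trione synthesis); the second equivalent C-acylates the acidic unsubstituted ring carbon and drives the sequence to one product.

**Step 2**
Reactants: 4 ethoxalyl cyclopentanetrione
Product: 5 3-(prop-2-en-1-yl)cyclopentane-1,2,4-trione (enolised)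
Conditions: aq. H3PO4, reflux
Reagents that add atoms: none
Why: Hydrolytic retro-Claisen removal of the ethoxalyl group from the β-tricarbonyl (standard second stage of the trione synthesis); the terminal alkene should tolerate hot dilute acid, which is why allyl and not prenyl is carried here.

**Step 3**
Reactants: 6 3,3-diethoxyprop-1-ene (acrolein diethyl acetal)
Product: 8 2-bromo-3,3-diethoxyprop-1-ene, via dibromide 7 (not isolated)
Conditions: Br2, CH2Cl2, −10 °C; then KOtBu, THF, 0 °C
Reagents that add atoms: bromine, BrBr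
Why: Bromine addition followed by E2 loss of HBr through the more acidic C2–H gives the 2-bromovinyl acetal (bromination–dehydrobromination).

**Step 4**
Reactants: 8 2-bromo-3,3-diethoxyprop-1-ene
Product: 11 3-(diethoxymethyl)-2-methylbut-3-en-2-yl acetate, via vinyllithium 9 (not isolated), via lithium alkoxide 10 (not isolated)
Conditions: t-BuLi (2 equiv), Et2O, −78 °C; acetone; then Ac2O, −78 °C to rt; aq. NH4Cl
Reagents that add atoms: acetone, CC(C)=O; acetic anhydride, CC(=O)OC(C)=O
Why: Bromine–lithium exchange gives the α-acrolein anion equivalent, which adds to acetone; the tertiary lithium alkoxide is acetylated in the same flask.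

**Step 5**
Reactants: 11 acetal acetate
Product: 12 3-formyl-2-methylbut-3-en-2-yl acetate [2-(2-acetoxypropan-2-yl)prop-2-enal]
Conditions: oxalic acid, wet SiO2, CH2Cl2, rt; used crude
Reagents that add atoms: water, O
Why: Mild acetal hydrolysis unmasks the α-substituted acrolein without ionising the tertiary allylic acetate.

**Step 6**
Reactants: 5 3-(prop-2-en-1-yl)cyclopentane-1,2,4-trione; 12 3-formyl-2-methylbut-3-en-2-yl acetate
Product: 14 (1R,3S,5S)-2,2-dimethyl-6,7,8-trioxo-1-(prop-2-en-1-yl)bicyclo[3.2.1]octane-3-carbaldehyde, via trione enal 13 (not isolated)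
Conditions: Cs2CO3 (2.5 equiv), 2,7-bis[(O-allylhydrocinchonidinium-N-yl)methyl]naphthalene dibromide (10 mol %), CH2Cl2, 4 Å MS, −50 to −20 °C; aq. NH4Cl
Reagents that add atoms: none
Why: Alkylative α,α′-annulation of a cyclic β-dicarbonyl bis-nucleophile with an α-(1-acyloxyalkyl)acrolein (tandem Michael addition, E1cB loss of acetate and intramolecular Michael addition, the reaction type known for acylphloroglucinols and cyclic β-keto esters): in the dianion of 5 the last-formed, less stabilised enolate carbon (the unsubstituted ring carbon) adds first to the CH2 terminus, the allyl-bearing carbon then closes ring B on the Me2C= terminus in a 6-endo-trig Michael addition, the chiral ammonium ion pair selects the enolate face in this closure (C1 and, because the one-carbon bridge can only be cis, C5), and the epimerisable aldehyde settles exo at C7, anti to the dione bridge.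

**Step 7**
Reactants: 14 bicyclo[3.2.1]octanetrione aldehyde
Product: 16 (1S,5R,7S)-2-methoxy-8,8-dimethyl-4,9-dioxo-1-(prop-2-en-1-yl)bicyclo[3.3.1]non-2-ene-7-carbaldehyde, via diketone 15 (not isolated)
Conditions: CH2N2 (2.2 equiv), Et2O–MeOH (10:1), −20 to 0 °C
Reagents that add atoms: diazomethane, C=[N+]=[N-]
Why: Diazomethane attacks C4 (the dione carbonyl beside the C5–H bridgehead; attack at C2 would lead to the same product), and the diazonium betaine loses N2 with 1,2-shift of the acyl carbon C2 onto the new carbon, which becomes C3; the enol of diketone 15 is then O-methylated by the second equivalent. This is the Büchner–Curtius–Schlotterbeck (Tiffeneau–Demjanov-type) homologation, in the variant long known for strained cyclic α-diketones such as camphorquinone and acenaphthenequinone, which give ring-enlarged β-diketone enol ethers. No ring is closed and no stereocentre is made: the five-membered ring C1–C2–C4–C5–C9 is enlarged to the six-membered ring A, while C1, C5 and C7 are spectators. The step needs selectivity for the dione over the C9 ketone and the aldehyde; the strain and mutual activation of the two non-enolisable vicinal carbonyls, the shielding of C9 by both bridgeheads and the use of only two equivalents at low temperature should secure it. It needs acyl migration rather than migration of C5 or epoxide closure; C5 is deactivated as a migrating group by its C9 carbonyl, the acyl shift relieves the eclipsed dione, and methanol as co-solvent disfavours the epoxide. Methylation is wanted on O2 so that the ketone stays next to the C5–H needed in step 12; any 4-methoxy isomer is returned to 15 by mild hydrolysis and methylated again.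

**Step 8**
Reactants: 16 enol ether aldehyde
Product: 17 (1S,5R,7S)-7-(1-hydroxyprop-2-en-1-yl)-2-methoxy-8,8-dimethyl-1-(prop-2-en-1-yl)bicyclo[3.3.1]non-2-ene-4,9-dione (carbinol epimers)
Conditions: CH2=CHMgBr (1.1 equiv), THF, −78 °C; aq. NH4Cl
Reagents that add atoms: vinylmagnesium bromide, C=C[Mg]Br
Why: Chemoselective Grignard 1,2-addition to the aldehyde, the most electrophilic carbonyl (C9 is flanked by two bridgeheads, C4 is a vinylogous ester carbonyl); the carbinol centre is removed in step 10, so its configuration does not matter.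

**Step 9**
Reactants: 17 allylic alcohol
Product: 18 1-[(1S,5R,7S)-2-methoxy-8,8-dimethyl-4,9-dioxo-1-(prop-2-en-1-yl)bicyclo[3.3.1]non-2-en-7-yl]prop-2-en-1-yl acetate
Conditions: Ac2O, Et3N, DMAP (cat.), CH2Cl2, 0 °C to rt
Reagents that add atoms: acetic anhydride, CC(=O)OC(C)=O
Why: DMAP-catalysed acetylation of the secondary allylic alcohol to give the π-allyl precursor.

**Step 10**
Reactants: 18 allylic acetate
Product: 19 (1S,5R,7S)-2-methoxy-8,8-dimethyl-1,7-di(prop-2-en-1-yl)bicyclo[3.3.1]non-2-ene-4,9-dione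
Conditions: Pd(OAc)2 (5 mol %), PBu3, HCO2NH4, dioxane, 100 °C
Reagents that add atoms: none
Why: Palladium-catalysed formate reduction of the allylic acetate: the π-allylpalladium formate delivers hydride to the more substituted terminus, giving the terminal alkene, and C7 is not touched (this aldehyde-to-allyl sequence is precedented on the same bicyclic skeleton).

**Step 11**
Reactants: 19 diallyl enol ether
Product: 20 (1S,5R,7S)-2-methoxy-8,8-dimethyl-1,7-bis(3-methylbut-2-en-1-yl)bicyclo[3.3.1]non-2-ene-4,9-dione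
Conditions: second-generation Grubbs catalyst RuCl2(=CHPh)(H2IMes)(PCy3) (5 mol %), 2-methylbut-2-ene (excess), CH2Cl2, 40 °C
Reagents that add atoms: 2-methylbut-2-ene, CC=C(C)C
Why: Olefin cross-metathesis turns both terminal allyl groups into prenyl groups; the C2=C3 enol ether double bond is inert, and the step is placed before the geranyl chain is present.

**Step 12**
Reactants: 20 diprenyl enol ether; 21 (2E)-1-bromo-3,7-dimethylocta-2,6-diene (geranyl bromide)
Product: 23 (1S,5R,7S)-5-[(2E)-3,7-dimethylocta-2,6-dien-1-yl]-2-methoxy-8,8-dimethyl-1,7-bis(3-methylbut-2-en-1-yl)bicyclo[3.3.1]non-2-ene-4,9-dione, via bridgehead organolithium 22 (not isolated)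
Conditions: LiN(i-Pr)2 (1.2 equiv), THF, −78 °C; then 21, −78 to 0 °C
Reagents that add atoms: none
Why: Bridgehead lithiation–alkylation, precedented for bicyclo[3.3.1]nonane-2,4,9-trione methyl enol ethers: C5–H is the only sp3 C–H flanked by two carbonyls (C4 and C9), the carbanion is held in place by the bicycle, and SN2 alkylation by the allylic bromide gives retention.

**Step 13**
Reactants: 24 3,4-dihydroxybenzoic acid (protocatechuic acid)
Product: 25 3,4-diacetoxybenzoic acid
Conditions: Ac2O (excess), H2SO4 (cat.), 60 °C; then H2O, rt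
Reagents that add atoms: acetic anhydride, CC(=O)OC(C)=O
Why: Acid-catalysed O-acetylation of both phenols (the acetylation used for salicylic acid); water in the work-up hydrolyses excess anhydride and any mixed anhydride of the carboxylic acid.

**Step 14**
Reactants: 25 3,4-diacetoxybenzoic acid
Product: 26 3,4-diacetoxybenzoyl chloride
Conditions: (COCl)2 (1.5 equiv), DMF (cat.), CH2Cl2, 0 °C to rt; concentrated and used crude
Reagents that add atoms: oxalyl chloride, O=C(Cl)C(Cl)=O
Why: Acid chloride formation through the catalytic Vilsmeier-type chloroiminium species; the aryl acetates are inert under these acidic, non-nucleophilic conditions.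

**Step 15**
Reactants: 23 geranylated enol ether; 26 3,4-diacetoxybenzoyl chloride
Product: 28 4-{[(1S,5S,7S)-5-[(2E)-3,7-dimethylocta-2,6-dien-1-yl]-2-methoxy-8,8-dimethyl-1,7-bis(3-methylbut-2-en-1-yl)-4,9-dioxobicyclo[3.3.1]non-2-en-3-yl]carbonyl}-1,2-phenylene diacetate, via vinyllithium 27 (not isolated)
Conditions: lithium 2,2,6,6-tetramethylpiperidide (1.5 equiv), THF, −78 °C; then 26, −78 °C
Reagents that add atoms: none
Why: α-Lithiation of the β-methoxy enone at C3 (the only acidic position left) and C-acylation by the acid chloride, precedented on this ring system; the acid chloride reacts much faster than the aryl acetates at −78 °C.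

**Step 16**
Reactants: 28 aroylated enol ether diacetate
Product: 29 (1R,5R,7S)-3-(3,4-dihydroxybenzoyl)-5-[(2E)-3,7-dimethylocta-2,6-dien-1-yl]-4-hydroxy-8,8-dimethyl-1,7-bis(3-methylbut-2-en-1-yl)bicyclo[3.3.1]non-3-ene-2,9-dione (target)
Conditions: LiOH, dioxane–H2O (degassed), 90 °C; then aq. HCl to pH 3
Reagents that add atoms: lithium hydroxide, [Li+].[OH-]
Why: Hydroxide cleaves the vinylogous methyl ester by addition–elimination at C2 and saponifies both aryl acetates in one operation; no stereocentre is touched and oxygen is excluded to protect the catechol.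

**Compound list**
1 | hex-5-en-2-one | CC(=O)CCC=C | starting material
2 | diethyl oxalate | CCOC(=O)C(=O)OCC | starting material
3 | ethyl 2,4-dioxooct-7-enoate | CCOC(=O)C(=O)CC(=O)CCC=C | intermediate
4 | ethyl 2-oxo-2-[2,3,5-trioxo-4-(prop-2-en-1-yl)cyclopentyl]acetate | C=CCC1C(=O)C(C(=O)C(=O)OCC)C(=O)C1=O | intermediate
5 | 3-(prop-2-en-1-yl)cyclopentane-1,2,4-trione | C=CCC1C(=O)CC(=O)C1=O | intermediate
6 | 3,3-diethoxyprop-1-ene | C=CC(OCC)OCC | starting material
7 | 2,3-dibromo-1,1-diethoxypropane | BrCC(Br)C(OCC)OCC | intermediate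
8 | 2-bromo-3,3-diethoxyprop-1-ene | C=C(Br)C(OCC)OCC | intermediate
9 | (3,3-diethoxyprop-1-en-2-yl)lithium | [Li]C(=C)C(OCC)OCC | intermediate
10 | lithium 3-(diethoxymethyl)-2-methylbut-3-en-2-olate | [Li+].[O-]C(C)(C)C(=C)C(OCC)OCC | intermediate
11 | 3-(diethoxymethyl)-2-methylbut-3-en-2-yl acetate | CC(=O)OC(C)(C)C(=C)C(OCC)OCC | intermediate
12 | 3-formyl-2-methylbut-3-en-2-yl acetate | CC(=O)OC(C)(C)C(=C)C=O | intermediate
13 | 3-methyl-2-{[2,3,5-trioxo-4-(prop-2-en-1-yl)cyclopentyl]methyl}but-2-enal | C=CCC1C(=O)C(CC(C=O)=C(C)C)C(=O)C1=O | intermediate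
14 | (1R,3S,5S)-2,2-dimethyl-6,7,8-trioxo-1-(prop-2-en-1-yl)bicyclo[3.2.1]octane-3-carbaldehyde (aldehyde exo, anti to the dione bridge) | [C@@H]12C[C@H](C=O)C(C)(C)[C@@](CC=C)(C(=O)C1=O)C2=O | intermediate
15 | (1S,5R,7S)-8,8-dimethyl-2,4,9-trioxo-1-(prop-2-en-1-yl)bicyclo[3.3.1]nonane-7-carbaldehyde | [C@@H]12C[C@H](C=O)C(C)(C)[C@@](CC=C)(C(=O)CC1=O)C2=O | intermediate
16 | (1S,5R,7S)-2-methoxy-8,8-dimethyl-4,9-dioxo-1-(prop-2-en-1-yl)bicyclo[3.3.1]non-2-ene-7-carbaldehyde | [C@@H]12C[C@H](C=O)C(C)(C)[C@@](CC=C)(C(OC)=CC1=O)C2=O | intermediate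
17 | (1S,5R,7S)-7-(1-hydroxyprop-2-en-1-yl)-2-methoxy-8,8-dimethyl-1-(prop-2-en-1-yl)bicyclo[3.3.1]non-2-ene-4,9-dione (carbinol epimers) | [C@@H]12C[C@H](C(O)C=C)C(C)(C)[C@@](CC=C)(C(OC)=CC1=O)C2=O | intermediate
18 | 1-[(1S,5R,7S)-2-methoxy-8,8-dimethyl-4,9-dioxo-1-(prop-2-en-1-yl)bicyclo[3.3.1]non-2-en-7-yl]prop-2-en-1-yl acetate | [C@@H]12C[C@H](C(OC(C)=O)C=C)C(C)(C)[C@@](CC=C)(C(OC)=CC1=O)C2=O | intermediate
19 | (1S,5R,7S)-2-methoxy-8,8-dimethyl-1,7-di(prop-2-en-1-yl)bicyclo[3.3.1]non-2-ene-4,9-dione | [C@@H]12C[C@H](CC=C)C(C)(C)[C@@](CC=C)(C(OC)=CC1=O)C2=O | intermediate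
20 | (1S,5R,7S)-2-methoxy-8,8-dimethyl-1,7-bis(3-methylbut-2-en-1-yl)bicyclo[3.3.1]non-2-ene-4,9-dione | [C@@H]12C[C@H](CC=C(C)C)C(C)(C)[C@@](CC=C(C)C)(C(OC)=CC1=O)C2=O | intermediate
21 | (2E)-1-bromo-3,7-dimethylocta-2,6-diene | CC(C)=CCC/C(C)=C/CBr | starting material
22 | C5 bridgehead lithium derivative of 20 (lithium exo, in place of H) | [Li][C@@]12C[C@H](CC=C(C)C)C(C)(C)[C@@](CC=C(C)C)(C(OC)=CC1=O)C2=O | intermediate
23 | (1S,5R,7S)-5-[(2E)-3,7-dimethylocta-2,6-dien-1-yl]-2-methoxy-8,8-dimethyl-1,7-bis(3-methylbut-2-en-1-yl)bicyclo[3.3.1]non-2-ene-4,9-dione | CC(C)=CCC/C(C)=C/C[C@@]12C[C@H](CC=C(C)C)C(C)(C)[C@@](CC=C(C)C)(C(OC)=CC1=O)C2=O | intermediate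
24 | 3,4-dihydroxybenzoic acid | Oc1ccc(cc1O)C(=O)O | starting material
25 | 3,4-diacetoxybenzoic acid | CC(=O)Oc1ccc(cc1OC(C)=O)C(=O)O | intermediate
26 | 3,4-diacetoxybenzoyl chloride | CC(=O)Oc1ccc(cc1OC(C)=O)C(Cl)=O | intermediate
27 | C3 lithium derivative of 23 | CC(C)=CCC/C(C)=C/C[C@@]12C[C@H](CC=C(C)C)C(C)(C)[C@@](CC=C(C)C)(C(OC)=C([Li])C1=O)C2=O | intermediate
28 | 4-{[(1S,5S,7S)-5-[(2E)-3,7-dimethylocta-2,6-dien-1-yl]-2-methoxy-8,8-dimethyl-1,7-bis(3-methylbut-2-en-1-yl)-4,9-dioxobicyclo[3.3.1]non-2-en-3-yl]carbonyl}-1,2-phenylene diacetate | CC(C)=CCC/C(C)=C/C[C@@]12C[C@H](CC=C(C)C)C(C)(C)[C@@](CC=C(C)C)(C(OC)=C(C(=O)c3ccc(OC(C)=O)c(OC(C)=O)c3)C1=O)C2=O | intermediate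
29 | (1R,5R,7S)-3-(3,4-dihydroxybenzoyl)-5-[(2E)-3,7-dimethylocta-2,6-dien-1-yl]-4-hydroxy-8,8-dimethyl-1,7-bis(3-methylbut-2-en-1-yl)bicyclo[3.3.1]non-3-ene-2,9-dione | CC(C)=CCC/C(C)=C/C[C@@]12C[C@H](CC=C(C)C)C(C)(C)[C@@](CC=C(C)C)(C(=O)C(C(=O)c3ccc(O)c(O)c3)=C1O)C2=O | target

**Totals**
Total steps: 16. Longest linear sequence: 12 (steps 3–12, 15 and 16, from 6).

**Steps most likely to fail**

Step 6. The chiral ion pair may discriminate poorly between the enolate faces in the ring-closing Michael addition, or induce the opposite sense, in which case the pseudo-enantiomeric cinchoninium salt is the first remedy. The first alkylation may also occur at the allyl-bearing carbon, and carbonate may open the non-enolisable trione by retro-Claisen cleavage. The fallback takes the chirality from a kinetic resolution instead and sets out from 5 and 12. With KN(SiMe3)2 in THF at −78 to 0 °C and no chiral salt, the annulation should give 14 together with its mirror image, the ent-trione aldehyde F1. Steps 7–11 then carry the mirror-image series along beside 14–20: the ent-diketone F2, which is not isolated, the ent-enol ether aldehyde F3, the ent-allylic alcohol F4, the ent-allylic acetate F5, the ent-diallyl compound F6 and the ent-diprenyl compound F7. In step 12, LiN(i-Pr)2 is replaced by a chiral bis-lithium amide made from (1R,2R)-1,2-diphenyl-N,N′-bis[(R)-1-phenylethyl]ethane-1,2-diamine, n-BuLi and LiCl, or by its antipode, whichever deprotonates 20 faster; this kinetic resolution is known for bridgehead lithiation of this ring system. Only 20 should be deprotonated and geranylated, the ent-diprenyl compound F7 is left behind and separated, and the route is rejoined at 23.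

Step 7. The betaine may close to a spiro-epoxide instead of undergoing the acyl shift, excess reagent may homologate the aldehyde, and methylation may go to the wrong oxygen. The fallback sets out from 14. The aldehyde is first masked as the dimethyl acetal F8 by CH(OMe)3 and pyridinium p-toluenesulfonate in MeOH. The insertion can then be run with a larger excess of diazomethane in a methanol-rich medium, through the diketone acetal F9 to the enol ether acetal F10. Mild hydrolysis by pyridinium p-toluenesulfonate in wet acetone returns to the route at 16.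

Step 12. Deprotonation may be slow or may occur at the C3 vinyl position instead of the bridgehead, and the base or the carbanion may consume geranyl bromide by elimination. The fallback sets out from 20. C3 is first blocked as the C-silyl enol ether F11 by lithium 2,2,6,6-tetramethylpiperidide in the presence of Me3SiCl. The bridgehead, now the only acidic C–H, is lithiated with LiN(i-Pr)2 and geranylated to the silylated geranyl compound F12. Bu4NF then removes the silyl group and the route is rejoined at 23.

**Further compounds**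
F1 | step 6 | (1S,3R,5R)-2,2-dimethyl-6,7,8-trioxo-1-(prop-2-en-1-yl)bicyclo[3.2.1]octane-3-carbaldehyde (mirror image of 14) | [C@H]12C[C@@H](C=O)C(C)(C)[C@](CC=C)(C(=O)C1=O)C2=O
F2 | step 6 | (1R,5S,7R)-8,8-dimethyl-2,4,9-trioxo-1-(prop-2-en-1-yl)bicyclo[3.3.1]nonane-7-carbaldehyde (mirror image of 15) | [C@H]12C[C@@H](C=O)C(C)(C)[C@](CC=C)(C(=O)CC1=O)C2=O
F3 | step 6 | (1R,5S,7R)-2-methoxy-8,8-dimethyl-4,9-dioxo-1-(prop-2-en-1-yl)bicyclo[3.3.1]non-2-ene-7-carbaldehyde (mirror image of 16) | [C@H]12C[C@@H](C=O)C(C)(C)[C@](CC=C)(C(OC)=CC1=O)C2=O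
F4 | step 6 | (1R,5S,7R)-7-(1-hydroxyprop-2-en-1-yl)-2-methoxy-8,8-dimethyl-1-(prop-2-en-1-yl)bicyclo[3.3.1]non-2-ene-4,9-dione (mirror image of 17) | [C@H]12C[C@@H](C(O)C=C)C(C)(C)[C@](CC=C)(C(OC)=CC1=O)C2=O
F5 | step 6 | 1-[(1R,5S,7R)-2-methoxy-8,8-dimethyl-4,9-dioxo-1-(prop-2-en-1-yl)bicyclo[3.3.1]non-2-en-7-yl]prop-2-en-1-yl acetate (mirror image of 18) | [C@H]12C[C@@H](C(OC(C)=O)C=C)C(C)(C)[C@](CC=C)(C(OC)=CC1=O)C2=O
F6 | step 6 | (1R,5S,7R)-2-methoxy-8,8-dimethyl-1,7-di(prop-2-en-1-yl)bicyclo[3.3.1]non-2-ene-4,9-dione (mirror image of 19) | [C@H]12C[C@@H](CC=C)C(C)(C)[C@](CC=C)(C(OC)=CC1=O)C2=O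
F7 | step 6 | (1R,5S,7R)-2-methoxy-8,8-dimethyl-1,7-bis(3-methylbut-2-en-1-yl)bicyclo[3.3.1]non-2-ene-4,9-dione (mirror image of 20) | [C@H]12C[C@@H](CC=C(C)C)C(C)(C)[C@](CC=C(C)C)(C(OC)=CC1=O)C2=O
F8 | step 7 | (1R,3S,5S)-3-(dimethoxymethyl)-2,2-dimethyl-1-(prop-2-en-1-yl)bicyclo[3.2.1]octane-6,7,8-trione | [C@@H]12C[C@H](C(OC)OC)C(C)(C)[C@@](CC=C)(C(=O)C1=O)C2=O
F9 | step 7 | (1S,5R,7S)-7-(dimethoxymethyl)-8,8-dimethyl-1-(prop-2-en-1-yl)bicyclo[3.3.1]nonane-2,4,9-trione | [C@@H]12C[C@H](C(OC)OC)C(C)(C)[C@@](CC=C)(C(=O)CC1=O)C2=O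
F10 | step 7 | (1S,5R,7S)-7-(dimethoxymethyl)-2-methoxy-8,8-dimethyl-1-(prop-2-en-1-yl)bicyclo[3.3.1]non-2-ene-4,9-dione | [C@@H]12C[C@H](C(OC)OC)C(C)(C)[C@@](CC=C)(C(OC)=CC1=O)C2=O
F11 | step 12 | 3-(trimethylsilyl) derivative of 20 | [C@@H]12C[C@H](CC=C(C)C)C(C)(C)[C@@](CC=C(C)C)(C(OC)=C([Si](C)(C)C)C1=O)C2=O
F12 | step 12 | 3-(trimethylsilyl) derivative of 23 | CC(C)=CCC/C(C)=C/C[C@@]12C[C@H](CC=C(C)C)C(C)(C)[C@@](CC=C(C)C)(C(OC)=C([Si](C)(C)C)C1=O)C2=O
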